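Late in a run, once the incoming ligand has been taken up, the concentration to watch is that of free starting complex, because the third exchange competes with it for whatever ligand remains.

| flask | starting complex | incoming ligand | time |
|---|---|---|---|
| birch | 1.0 M | 0.500 equiv | 4.0 min |
| cedar | 1.0 M | 0.750 equiv | 4.0 min |
| oak | 1.0 M | 1.10 equiv | 4.0 min |

    complex with two exchanged + incoming ligand → leaving ligand + complex with three exchanged (k1 = 0.0105 M⁻¹ s⁻¹)
    leaving ligand + starting complex ⇌ idle adduct, settled at all times (K2 = 81.6 M⁻¹)
    starting complex ⇌ dormant form (K3 = 0.552, k3 = 0.00230 s⁻¹)
    starting complex + incoming ligand → leaving ligand + complex with one exchanged (k4 = 0.263 M⁻¹ s⁻¹)
    complex with one exchanged + incoming ligand → leaving ligand + complex with two exchanged (k5 = 0.285 M⁻¹ s⁻¹)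
    complex with three exchanged + incoming ligand → leaving ligand + complex with four exchanged (k6 = 0.290 M⁻¹ s⁻¹)

- which of these there is most of at the end, counted by the starting complex in it, birch (complex with three exchanged / starting complex / complex with one exchanged / complex with four exchanged / complex with two exchanged)
- which of these there is most of at the end, counted by the starting complex in it, cedar (complex with three exchanged / starting complex / complex with one exchanged / complex with four exchanged / complex with two exchanged)
- which of these there is most of at the end, counted by the starting complex in it, oak (complex with three exchanged / starting complex / complex with one exchanged / complex with four exchanged / complex with two exchanged)
- the largest of these amounts at the end, in percent of the starting complex charged, birch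
- the largest of these amounts at the end, in percent of the starting complex charged, cedar
- the largest of these amounts at the end, in percent of the starting complex charged, oak

Each exchange frees a leaving ligand, and that ligand goes into the idle adduct, since the adduct constant times the starting concentration is 82 in birch. The third exchange has a constant 27.1 times smaller than the second, so the complex with two exchanged should be the resting state of the chain. A complex stopping there has released two leaving ligands, which lock two more starting complexes. The dormant form is left out of this count, its forward step being 57 times slower than the first exchange just after the start in birch. Free starting complex then lasts up to 0.667 equiv of ligand. Birch lies below that mark, and there this reckoning cannot choose between one and two exchanged, the two constants being close, so it gives no birch number. Cedar and oak lie above it, and past the mark the adduct feeds the chain. Two ligands per complex then give a ceiling of 37.5 % in cedar and 55.0 % in oak.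

The weak link is the stall itself. At the oak ceiling, the adduct balance leaves free starting complex at 0.00848 M, so ligand reaches the complex with two exchanged 2.59 times as fast as it reaches starting complex. The reckoning therefore drops the oak ceiling. The complex with two exchanged stops growing where those two rates are equal, since one route feeds it and the other drains it. Putting the same balance into that equality, with 0.307 as the ratio of constants, gives the plateau 45.6 %: the amount of complex with two exchanged at which its loss to the third exchange equals its supply from free starting complex. Cedar's ceiling stands below the plateau, so the reckoning keeps 37.5 % for cedar, while oak's stands above it, so oak gets the plateau.

The forecast names complex with one exchanged at 22.5 % for birch, complex with two exchanged at 30 % for cedar and complex with two exchanged at 40 % for oak, on the ground that “each exchange removes about two free starting complexes”. Its cedar and oak amounts are lower than those reckoned here.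

The flask gives complex with one exchanged at 22.0 % in birch, complex with two exchanged at 30.1 % in cedar and complex with two exchanged at 40.4 % in oak, the forecast's choices and, within the margin, its amounts, with oak 5.2 percentage points under the plateau. In oak the complex with two exchanged reads 39.8 % after 0.800 min and 40.4 % after 40.0 min. The plateau contains the charge of starting complex but not that of incoming ligand, so with the starting complex held at 1.0 M it goes over to the neighbour with 1.20 equiv of incoming ligand: there the complex with two exchanged reads 39.6 %, and the complex with four exchanged 8.59 %, against 5.72 % in oak.

(Its constants belong to no real substance.)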